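Everything rests on cutting the ten-membered carbocycle at C1–C2. The target has a secondary alcohol at C2, flanked by C3 (one oxidation level below a ketone) and by the C1 methylene leading to C10, whose methyl (C14) is one hydrogenation away from an exocyclic alkene: the homoallylic α-ketol pattern that a [2,3]-sigmatropic (Wittig) rearrangement of an α-allyloxy ketone enolate leaves behind. The precursor is therefore the eleven-membered allyl ether 25, whose oxygen bridges C2 and C14 in a ring that also holds the Z-enone, the trans-fused γ-lactone carbons C6 and C7 and the silylated C9 carbinol. One enolisation contracts this ring to the carbocycle, makes C1–C2, frees the C2 hydroxyl, sets C2 and unveils the C10 methylene.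

Key step: step 16

Remark: germacranolide numbering is used for all intermediates (ring C1–C10; C11/C12 lactone; C13 lactone methylene; C14 on C10; C15 on C4); TBS = tert-butyldimethylsilyl; metal alkoxides, enolates and borate esters that are only protonated or hydrolysed on work-up are not numbered; 1, 3, 8, 9, 17, 36 and the CBS catalyst are taken as commercial.

Step 1
Reactants: 1 (S)-5-(hydroxymethyl)furan-2(5H)-one
Product: 2 (S)-5-[(TBS-oxy)methyl]furan-2(5H)-one
Conditions: TBSCl, imidazole, CH2Cl2, 0 °C to rt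
Reagents that add atoms: tert-butyldimethylsilyl chloride (TBSCl), CC(C)(C)[Si](C)(C)Cl
Why: Silylation of a primary alcohol under chloride–imidazole conditions should go cleanly; the stereocentre (future C6) is bought, and the bulky silyloxymethyl group is there to shield one butenolide face in step 2.

Step 2
Reactants: 2 (S)-5-[(TBS-oxy)methyl]furan-2(5H)-one; 3 vinylmagnesium bromide
Product: 4 (4R,5S)-5-[(TBS-oxy)methyl]-4-vinyldihydrofuran-2(3H)-one (4,5-trans)
Conditions: CuI, THF–Me2S, −78 to −40 °C; aq. NH4Cl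
Reagents that add atoms: none
Why: Conjugate addition of the vinyl cuprate to the butenolide should occur anti to the C5 silyloxymethyl group (substrate control), which sets C7 trans to C6.

Step 3
Reactants: 4 (4R,5S)-5-[(TBS-oxy)methyl]-4-vinyldihydrofuran-2(3H)-one
Product: 6 (4S,5S)-5-[(TBS-oxy)methyl]-4-(2-hydroxyethyl)dihydrofuran-2(3H)-one, via B-alkyl-9-borabicyclononane 5 (not isolated)
Conditions: 9-BBN, THF, 0 °C to rt; then H2O2, aq. NaOAc, 0 °C
Reagents that add atoms: hydrogen peroxide, OO
Why: Hydroboration–oxidation with 9-BBN should place boron and then oxygen on the terminal vinyl carbon (C9) and leave the lactone untouched; no stereocentre is formed.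

Step 4
Reactants: 6 (4S,5S)-5-[(TBS-oxy)methyl]-4-(2-hydroxyethyl)dihydrofuran-2(3H)-one
Product: 7 (4S,5S)-5-[(TBS-oxy)methyl]-4-(2-oxoethyl)dihydrofuran-2(3H)-one
Conditions: Dess–Martin periodinane, NaHCO3, CH2Cl2, 0 °C to rt
Reagents that add atoms: none
Why: Dess–Martin oxidation of a primary alcohol to the aldehyde is mild and neutral and should not touch the silyl ether or the lactone.

Step 5
Reactants: 8 2,2-dimethoxyethanol; 9 2,3-dibromopropene
Product: 10 2-bromo-3-(2,2-dimethoxyethoxy)prop-1-ene
Conditions: NaH, THF, 0 °C; then 9, Bu4NI (cat.), 0 °C to rt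
Reagents that add atoms: none
Why: Williamson ether synthesis: the alkoxide of 8 should displace only the allylic bromide of 9 (the vinylic bromide is inert to SN2), giving the C1/C10/C14–O–C2–C3 linchpin.

Step 6
Reactants: 7 (4S,5S)-5-[(TBS-oxy)methyl]-4-(2-oxoethyl)dihydrofuran-2(3H)-one; 10 2-bromo-3-(2,2-dimethoxyethoxy)prop-1-ene
Product: 11 (4S,5S)-5-[(TBS-oxy)methyl]-4-[3-[(2,2-dimethoxyethoxy)methyl]-2-hydroxybut-3-en-1-yl]dihydrofuran-2(3H)-one (both C9 epimers)
Conditions: CrCl2, NiCl2 (cat.), DMF, rt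
Reagents that add atoms: none
Why: Nozaki–Hiyama–Kishi coupling: the alkenylchromium species from 10 should add to the aldehyde only (lactone and acetal are inert) and form the C9–C10 bond; C9 arises unselectively and is corrected in steps 7 and 8.

Step 7
Reactants: 11 the C9-epimeric allylic alcohols
Product: 12 (4S,5S)-5-[(TBS-oxy)methyl]-4-[3-[(2,2-dimethoxyethoxy)methyl]-2-oxobut-3-en-1-yl]dihydrofuran-2(3H)-one
Conditions: Dess–Martin periodinane, NaHCO3, CH2Cl2, 0 °C
Reagents that add atoms: none
Why: Dess–Martin oxidation of the allylic alcohol should give the α-methylene ketone without acid that could open the acetal, erasing the unselective C9 centre.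

Step 8
Reactants: 12 the α-methylene ketone
Product: 13 (4S,5S)-5-[(TBS-oxy)methyl]-4-[(2S)-3-[(2,2-dimethoxyethoxy)methyl]-2-hydroxybut-3-en-1-yl]dihydrofuran-2(3H)-one
Conditions: (R)-2-methyl-CBS-oxazaborolidine, catecholborane, toluene, −78 °C
Reagents that add atoms: none
Why: Corey–Bakshi–Shibata reduction: the catalyst should treat the α-substituted vinyl group as the large and the C8 methylene as the small substituent and deliver hydride to the face that gives the 9S allylic alcohol (reagent control), 1,2-reduction being favoured at low temperature.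

Step 9
Reactants: 13 the (9S)-allylic alcohol
Product: 14 (4S,5S)-4-[(2S)-2-(TBS-oxy)-3-[(2,2-dimethoxyethoxy)methyl]but-3-en-1-yl]-5-[(TBS-oxy)methyl]dihydrofuran-2(3H)-one
Conditions: TBSCl, imidazole, DMAP (cat.), DMF, rt to 40 °C
Reagents that add atoms: tert-butyldimethylsilyl chloride (TBSCl), CC(C)(C)[Si](C)(C)Cl
Why: Silylation of the secondary allylic alcohol with the chloride–imidazole system (not a silyl triflate, which would activate the dimethyl acetal) should give the base-stable C9 silyl ether needed in the key step.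

Step 10
Reactants: 14 the bis-silyl ether
Product: 15 (4S,5S)-4-[(2S)-2-(TBS-oxy)-3-[(2,2-dimethoxyethoxy)methyl]but-3-en-1-yl]-5-(hydroxymethyl)dihydrofuran-2(3H)-one
Conditions: HF·pyridine, pyridine, THF, 0 °C
Reagents that add atoms: none
Why: Selective desilylation: the unhindered primary silyl ether should be cleaved much faster than the hindered secondary allylic one under buffered HF·pyridine, which also leaves acetal and lactone intact.

Step 11
Reactants: 15 the primary alcohol
Product: 16 (4S,5S)-4-[(2S)-2-(TBS-oxy)-3-[(2,2-dimethoxyethoxy)methyl]but-3-en-1-yl]-5-formyldihydrofuran-2(3H)-one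
Conditions: Dess–Martin periodinane, NaHCO3, CH2Cl2, 0 °C; used crude
Reagents that add atoms: none
Why: Dess–Martin oxidation under buffered neutral conditions should give the sensitive α-acyloxy aldehyde without epimerisation at C6.

Step 12
Reactants: 16 the lactone aldehyde; 17 ethyltriphenylphosphonium iodide
Product: 21 (4S,5S)-4-[(2S)-2-(TBS-oxy)-3-[(2,2-dimethoxyethoxy)methyl]but-3-en-1-yl]-5-[(Z)-2-iodoprop-1-en-1-yl]dihydrofuran-2(3H)-one, via ethylidenetriphenylphosphorane 18 (not isolated), via (1-iodoethyl)triphenylphosphonium iodide 19 (not isolated), via (1-iodoethylidene)triphenylphosphorane 20 (not isolated)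
Conditions: 17, n-BuLi, THF, rt; I2, −78 °C; NaN(SiMe3)2, −78 to −20 °C; then 16, −78 °C to rt
Reagents that add atoms: iodine, II
Why: Wittig olefination with the α-iodo ylide (Stork–Zhao type) should give the Z-iodoalkene, iodine cis to C6, through the kinetically preferred cis-oxaphosphetane, which fixes the 4Z geometry and places the C15 methyl.

Step 13
Reactants: 21 the Z-iodoalkene acetal
Product: 23 (4S,5S)-4-[(2S)-2-(TBS-oxy)-3-[(2-oxoethoxy)methyl]but-3-en-1-yl]-5-[(Z)-2-iodoprop-1-en-1-yl]dihydrofuran-2(3H)-one, via collidinium salt 22 (not isolated)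
Conditions: Et3SiOTf, 2,4,6-collidine, CH2Cl2, 0 °C; then H2O
Reagents that add atoms: water, O
Why: Cleavage of a dimethyl acetal by silyl triflate and collidine through the N-(α-methoxyalkyl)collidinium salt, followed by hydrolysis, is a non-acidic acetal deprotection that should spare the secondary silyl ether, the lactone and the iodoalkene.

Step 14
Reactants: 23 the iodoalkene aldehyde
Product: 24 eleven-membered cyclic allyl ether alcohol (3RS,6S,7S,9S,4Z; ring C2–C3(OH)–C4(CH3)=C5–C6–C7–C8–C9(OTBS)–C10(=C1H2)–C14–O; γ-lactone trans-fused at C6/C7)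
Conditions: CrCl2, NiCl2 (cat.), DMSO, rt, 0.003 M, slow addition
Reagents that add atoms: none
Why: Intramolecular Nozaki–Hiyama–Kishi reaction: the alkenylchromium species formed at C4 with retention of the Z geometry should add to the C3 aldehyde and close the eleven-membered ring (11-exo-trig) at high dilution; both C3 epimers serve because C3 is oxidised next, and no palladium is used anywhere in the route because the lactone C6–O bond is allylic.

Step 15
Reactants: 24 the macrocyclic allylic alcohols
Product: 25 eleven-membered allyl ether keto lactone (6S,7S,9S,4Z; as 24 with C3=O)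
Conditions: Dess–Martin periodinane, NaHCO3, CH2Cl2, 0 °C to rt
Reagents that add atoms: none
Why: Dess–Martin oxidation of the allylic alcohol should give the Z-enone without E/Z isomerisation, completing the α-allyloxy ketone for the key step.

Step 16
Reactants: 25 the eleven-membered allyl ether keto lactone
Product: 27 ten-membered α-hydroxy enone (2S,6S,7S,9S,4Z; C2–OH; C3=O; exocyclic C10=C14H2; C9–OTBS; 6,7-trans γ-lactone), via lithium enolate 26 (not isolated)
Conditions: LiN(SiMe3)2 (1.05 equiv), THF, −78 to −40 °C; AcOH, −78 °C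
Reagents that add atoms: none
Why: Proposed new method: LiN(SiMe3)2 should remove a C2 proton, the only enolisable position of the enone (C4 is sp2 and the lactone C11 protons are far less acidic), and the lithium enolate 26 should rearrange by a concerted suprafacial [2,3]-sigmatropic shift in which, within a five-membered envelope array (C2, O, C14, C10, C1), C2 bonds to the methylene carbon C1 as the O–C14 bond is cleaved, so that the ether oxygen becomes the C2 alkoxide and C14 the new exocyclic methylene. The closest known reaction types are the [2,3]-Wittig rearrangement of open-chain α-allyloxy ketone and ester enolates and the [2,3]-Wittig ring contraction of macrocyclic bis-allylic and allyl propargyl ethers; a one-atom contraction across a 2-substituted allyl unit whose alkene is exocyclic to the ring has not been shown. The ten-membered carbocycle is closed by ring contraction (eleven to ten): the C1–C2 bond forms inside the existing ring, formally a 10-endo-trig bonding to the methylene terminus, so no macrocyclisation entropy is paid, and because the two CH2 termini of the allyl unit are equivalent only one constitution can result. The one new stereocentre, C2, is set by which face of the enolate carbon the tethered methylene can reach, that is by the conformation that the trans-fused lactone, the Z C4=C5 bond and the pseudo-equatorial C9 silyloxy group impose on the eleven-membered ring (substrate control, expected to give 2S but unproven). The step needs the [2,3] shift to beat the [3,3] shift (C3–C1 bonding), the [1,2] shift and fragmentation: the lithium counter-ion and low temperature favour the [2,3] path, the [3,3] alternative would have to build a quaternary C3 in a nine-membered ring, the alkoxide formed cannot revert, and one equivalent of base with a cold acetic acid quench avoids the enediolate that could expel the C6 carboxylate.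

Step 17
Reactants: 27 the ten-membered α-hydroxy enone
Product: 28 (2S,3R)-diol (2S,3R,6S,7S,9S,4Z; otherwise as 27)
Conditions: Zn(BH4)2, Et2O, −30 to 0 °C
Reagents that add atoms: none
Why: Chelation-controlled 1,2-reduction of an α-hydroxy ketone: zinc should bridge the C2 hydroxyl and the C3 carbonyl and hydride should attack the chelate from the side away from C1, giving the anti (2S,3R) diol and leaving the lactone and both alkenes alone.

Step 18
Reactants: 28 the (2S,3R)-diol
Product: 29 2,3-O-isopropylidene acetal of 28 (cis-fused dioxolane)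
Conditions: 2,2-dimethoxypropane, PPTS (cat.), CH2Cl2, rt
Reagents that add atoms: 2,2-dimethoxypropane, COC(C)(C)OC
Why: Acid-catalysed acetonide formation (transacetalisation) should tie the anti diol up as a cis-fused dioxolane, so that C9 alone can be acylated later and no acidic OH is present in step 20.

Step 19
Reactants: 29 the acetonide
Product: 30 (10R)-10,14-dihydro compound (2S,3R,6S,7S,9S,10R,4Z; C10–CH3)
Conditions: H2 (1 atm), RhCl(PPh3)3 (10 mol%), benzene–EtOH, rt
Reagents that add atoms: none
Why: Homogeneous hydrogenation with RhCl(PPh3)3 should reduce the 1,1-disubstituted C10=C14 bond and not the trisubstituted C4=C5 bond; hydrogen is expected to add to the methylene face opposite the bulky C9 silyloxy group in the conformer with H9 eclipsing the double bond (substrate control), which gives 10R.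

Step 20
Reactants: 30 the saturated lactone
Product: 34 α-methylene lactone (2S,3R,6R,7S,9S,10R,4Z; C11=C13H2; C9–OTBS; 2,3-acetonide), via lithium enolate 31 (not isolated), via Mannich base 32 (not isolated), via ammonium iodide 33 (not isolated)
Conditions: LiN(i-Pr)2, THF, −78 °C; Me2N=CH2 I, −78 °C to rt; then MeI, MeOH, rt; then aq. NaHCO3, EtOAc, rt
Reagents that add atoms: N,N-dimethylmethyleneiminium iodide (Eschenmoser's salt), C=[N+](C)C.[I-]
Why: α-Methylenation of a lactone by the Mannich–Eschenmoser sequence (enolate aminomethylation, N-methylation, base-induced elimination) should introduce C13 at C11, the only acidic position left in 30; the transient C11 centre is destroyed in the elimination.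

Step 21
Reactants: 34 the silylated α-methylene lactone
Product: 35 9-alcohol (C9–OH; otherwise as 34)
Conditions: HF·pyridine, pyridine, THF, 0 °C to rt
Reagents that add atoms: none
Why: Fluoride-mediated desilylation under buffered, non-basic conditions should free the C9 hydroxyl without harming the acetonide or the base-sensitive α-methylene lactone.

Step 22
Reactants: 35 the 9-alcohol; 36 angelic acid ((Z)-2-methylbut-2-enoic acid)
Product: 38 9-O-angeloyl 2,3-O-isopropylidene compound, via mixed anhydride 37 (not isolated)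
Conditions: 36, 2,4,6-trichlorobenzoyl chloride, Et3N, toluene, rt; then 35, toluene, 80 °C
Reagents that add atoms: none
Why: Yamaguchi-type esterification through the angelic 2,4,6-trichlorobenzoic mixed anhydride without DMAP is the established way to acylate hindered secondary alcohols with angelic acid while keeping the Z geometry (no isomerisation to the tiglate).

Step 23
Reactants: 38 the angelate acetonide
Product: 39 CNP0229085.1, (2S,3R,6R,7S,9S,10R,4Z)-9-angeloyloxy-2,3-dihydroxygermacra-4,11(13)-dien-12,6-olide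
Conditions: AcOH–H2O (4:1), 40 °C
Reagents that add atoms: none
Why: Mild acid hydrolysis of the acetonide should release the 2,3-diol; the angelate, the α-methylene lactone and the allylic C3–O bond tolerate aqueous acetic acid.

Compound list
1 | (S)-5-(hydroxymethyl)furan-2(5H)-one | O=C1C=C[C@@H](CO)O1 | starting material
2 | (S)-5-[(TBS-oxy)methyl]furan-2(5H)-one | O=C1C=C[C@@H](CO[Si](C)(C)C(C)(C)C)O1 | intermediate
3 | vinylmagnesium bromide | C=C[Mg]Br | starting material
4 | (4R,5S)-5-[(TBS-oxy)methyl]-4-vinyldihydrofuran-2(3H)-one | O=C1C[C@H](C=C)[C@@H](CO[Si](C)(C)C(C)(C)C)O1 | intermediate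
5 | B-alkyl-9-borabicyclo[3.3.1]nonane from 4 (boron on C9) | O=C1C[C@H](CCB2C3CCCC2CCC3)[C@@H](CO[Si](C)(C)C(C)(C)C)O1 | intermediate (not isolated)
6 | (4S,5S)-5-[(TBS-oxy)methyl]-4-(2-hydroxyethyl)dihydrofuran-2(3H)-one | O=C1C[C@H](CCO)[C@@H](CO[Si](C)(C)C(C)(C)C)O1 | intermediate
7 | (4S,5S)-5-[(TBS-oxy)methyl]-4-(2-oxoethyl)dihydrofuran-2(3H)-one | O=C1C[C@H](CC=O)[C@@H](CO[Si](C)(C)C(C)(C)C)O1 | intermediate
8 | 2,2-dimethoxyethanol | COC(CO)OC | starting material
9 | 2,3-dibromopropene | C=C(Br)CBr | starting material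
10 | 2-bromo-3-(2,2-dimethoxyethoxy)prop-1-ene | C=C(Br)COCC(OC)OC | intermediate
11 | (4S,5S)-5-[(TBS-oxy)methyl]-4-[3-[(2,2-dimethoxyethoxy)methyl]-2-hydroxybut-3-en-1-yl]dihydrofuran-2(3H)-one, C9 epimers | O=C1C[C@H](CC(O)C(=C)COCC(OC)OC)[C@@H](CO[Si](C)(C)C(C)(C)C)O1 | intermediate
12 | (4S,5S)-5-[(TBS-oxy)methyl]-4-[3-[(2,2-dimethoxyethoxy)methyl]-2-oxobut-3-en-1-yl]dihydrofuran-2(3H)-one | O=C1C[C@H](CC(=O)C(=C)COCC(OC)OC)[C@@H](CO[Si](C)(C)C(C)(C)C)O1 | intermediate
13 | (4S,5S)-5-[(TBS-oxy)methyl]-4-[(2S)-3-[(2,2-dimethoxyethoxy)methyl]-2-hydroxybut-3-en-1-yl]dihydrofuran-2(3H)-one | O=C1C[C@H](C[C@H](O)C(=C)COCC(OC)OC)[C@@H](CO[Si](C)(C)C(C)(C)C)O1 | intermediate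
14 | (4S,5S)-4-[(2S)-2-(TBS-oxy)-3-[(2,2-dimethoxyethoxy)methyl]but-3-en-1-yl]-5-[(TBS-oxy)methyl]dihydrofuran-2(3H)-one | O=C1C[C@H](C[C@H](O[Si](C)(C)C(C)(C)C)C(=C)COCC(OC)OC)[C@@H](CO[Si](C)(C)C(C)(C)C)O1 | intermediate
15 | (4S,5S)-4-[(2S)-2-(TBS-oxy)-3-[(2,2-dimethoxyethoxy)methyl]but-3-en-1-yl]-5-(hydroxymethyl)dihydrofuran-2(3H)-one | O=C1C[C@H](C[C@H](O[Si](C)(C)C(C)(C)C)C(=C)COCC(OC)OC)[C@@H](CO)O1 | intermediate
16 | (4S,5S)-4-[(2S)-2-(TBS-oxy)-3-[(2,2-dimethoxyethoxy)methyl]but-3-en-1-yl]-5-formyldihydrofuran-2(3H)-one | O=C1C[C@H](C[C@H](O[Si](C)(C)C(C)(C)C)C(=C)COCC(OC)OC)[C@@H](C=O)O1 | intermediate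
17 | ethyltriphenylphosphonium iodide | CC[P+](c1ccccc1)(c1ccccc1)c1ccccc1.[I-] | starting material
18 | ethylidenetriphenylphosphorane | CC=P(c1ccccc1)(c1ccccc1)c1ccccc1 | intermediate (not isolated)
19 | (1-iodoethyl)triphenylphosphonium iodide | CC(I)[P+](c1ccccc1)(c1ccccc1)c1ccccc1.[I-] | intermediate (not isolated)
20 | (1-iodoethylidene)triphenylphosphorane | CC(I)=P(c1ccccc1)(c1ccccc1)c1ccccc1 | intermediate (not isolated)
21 | (4S,5S)-4-[(2S)-2-(TBS-oxy)-3-[(2,2-dimethoxyethoxy)methyl]but-3-en-1-yl]-5-[(Z)-2-iodoprop-1-en-1-yl]dihydrofuran-2(3H)-one | O=C1C[C@H](C[C@H](O[Si](C)(C)C(C)(C)C)C(=C)COCC(OC)OC)[C@@H](/C=C(/C)\I)O1 | intermediate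
22 | 1-(1-methoxy-2-alkoxyethyl)-2,4,6-trimethylpyridinium triflate from 21 (one OMe of the acetal replaced by collidinium) | O=C1C[C@H](C[C@H](O[Si](C)(C)C(C)(C)C)C(=C)COCC(OC)[n+]2c(C)cc(C)cc2C)[C@@H](/C=C(/C)\I)O1.[O-]S(=O)(=O)C(F)(F)F | intermediate (not isolated)
23 | (4S,5S)-4-[(2S)-2-(TBS-oxy)-3-[(2-oxoethoxy)methyl]but-3-en-1-yl]-5-[(Z)-2-iodoprop-1-en-1-yl]dihydrofuran-2(3H)-one | O=C1C[C@H](C[C@H](O[Si](C)(C)C(C)(C)C)C(=C)COCC=O)[C@@H](/C=C(/C)\I)O1 | intermediate
24 | eleven-membered cyclic allyl ether alcohol (3RS,6S,7S,9S,4Z): 3-hydroxy, 9-O-TBS, C10=C1H2 methylene, O between C2 and C14, 6,7-trans γ-lactone | C1C(=O)O[C@@H]2/C=C(/C)C(O)COCC(=C)[C@@H](O[Si](C)(C)C(C)(C)C)C[C@@H]12 | intermediate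
25 | eleven-membered allyl ether keto lactone (6S,7S,9S,4Z): as 24 with C3=O | C1C(=O)O[C@@H]2/C=C(/C)C(=O)COCC(=C)[C@@H](O[Si](C)(C)C(C)(C)C)C[C@@H]12 | intermediate (key-step precursor)
26 | lithium C2=C3 enolate of 25 | [Li+].C1C(=O)O[C@@H]2/C=C(/C)C([O-])=COCC(=C)[C@@H](O[Si](C)(C)C(C)(C)C)C[C@@H]12 | intermediate (not isolated)
27 | ten-membered α-hydroxy enone (2S,6S,7S,9S,4Z): 2-hydroxy, 3-oxo, 9-O-TBS, exocyclic C10=C14H2, 6,7-trans γ-lactone | C1C(=O)O[C@@H]2/C=C(/C)C(=O)[C@@H](O)CC(=C)[C@@H](O[Si](C)(C)C(C)(C)C)C[C@@H]12 | intermediate (key-step product)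
28 | (2S,3R)-diol (2S,3R,6S,7S,9S,4Z), otherwise as 27 | C1C(=O)O[C@@H]2/C=C(/C)[C@@H](O)[C@@H](O)CC(=C)[C@@H](O[Si](C)(C)C(C)(C)C)C[C@@H]12 | intermediate
29 | 2,3-O-isopropylidene acetal of 28 | C1C(=O)O[C@@H]2/C=C(/C)[C@H]3OC(C)(C)O[C@H]3CC(=C)[C@@H](O[Si](C)(C)C(C)(C)C)C[C@@H]12 | intermediate
30 | (10R)-10,14-dihydro derivative of 29 (2S,3R,6S,7S,9S,10R,4Z) | C1C(=O)O[C@@H]2/C=C(/C)[C@H]3OC(C)(C)O[C@H]3C[C@@H](C)[C@@H](O[Si](C)(C)C(C)(C)C)C[C@@H]12 | intermediate
31 | lithium lactone enolate of 30 (C11=C12) | C1=C([O-])O[C@@H]2/C=C(/C)[C@H]3OC(C)(C)O[C@H]3C[C@@H](C)[C@@H](O[Si](C)(C)C(C)(C)C)C[C@@H]12.[Li+] | intermediate (not isolated)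
32 | 11-(dimethylaminomethyl) lactone from 30 (C11 epimers) | CN(C)CC1C(=O)O[C@@H]2/C=C(/C)[C@H]3OC(C)(C)O[C@H]3C[C@@H](C)[C@@H](O[Si](C)(C)C(C)(C)C)C[C@@H]12 | intermediate (not isolated)
33 | 11-(trimethylammoniomethyl) lactone iodide | C[N+](C)(C)CC1C(=O)O[C@@H]2/C=C(/C)[C@H]3OC(C)(C)O[C@H]3C[C@@H](C)[C@@H](O[Si](C)(C)C(C)(C)C)C[C@@H]12.[I-] | intermediate (not isolated)
34 | α-methylene lactone (2S,3R,6R,7S,9S,10R,4Z): C11=C13H2, 9-O-TBS, 2,3-acetonide | C=C1C(=O)O[C@@H]2/C=C(/C)[C@H]3OC(C)(C)O[C@H]3C[C@@H](C)[C@@H](O[Si](C)(C)C(C)(C)C)C[C@@H]12 | intermediate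
35 | 9-alcohol of 34 | C=C1C(=O)O[C@@H]2/C=C(/C)[C@H]3OC(C)(C)O[C@H]3C[C@@H](C)[C@@H](O)C[C@@H]12 | intermediate
36 | angelic acid, (Z)-2-methylbut-2-enoic acid | C/C=C(/C)C(=O)O | starting material
37 | angelic 2,4,6-trichlorobenzoic anhydride | C/C=C(/C)C(=O)OC(=O)c1c(Cl)cc(Cl)cc1Cl | intermediate (not isolated)
38 | 9-O-angeloyl 2,3-O-isopropylidene compound | C=C1C(=O)O[C@@H]2/C=C(/C)[C@H]3OC(C)(C)O[C@H]3C[C@@H](C)[C@@H](OC(=O)/C(C)=C\C)C[C@@H]12 | intermediate
39 | CNP0229085.1, (2S,3R,6R,7S,9S,10R,4Z)-9-angeloyloxy-2,3-dihydroxygermacra-4,11(13)-dien-12,6-olide | C=C1C(=O)O[C@@H]2/C=C(/C)[C@@H](O)[C@@H](O)C[C@@H](C)[C@@H](OC(=O)/C(C)=C\C)C[C@@H]12 | target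

Total step count: 23. Longest linear sequence: 22 steps (steps 1–4 and 6–23, from 1; step 5 is the only side branch).

Steps most likely to fail

1. Step 16 (proposed new method). The enolate may rearrange by the [3,3] or [1,2] path, fragment, or bond to the wrong C2 face. The fallback uses known chemistry, sets out from 23 and rejoins at 27: the C1–C2 bond is made on the open chain by an aza-enolate [2,3]-Wittig rearrangement of an allyloxyacetaldehyde hydrazone, and the ten-membered ring is then closed by a Nozaki–Hiyama–Kishi reaction. Condensation of 23 with a single enantiomer of 1-amino-2-(methoxymethyl)pyrrolidine should give the SAMP or RAMP hydrazone F1. LiN(i-Pr)2 (2.2 equiv, THF, −78 to −20 °C; the lactone is enolised reversibly) should trigger the [2,3]-shift to the (2S)-α-hydroxy hydrazone F2 under auxiliary control (the auxiliary enantiomer that gives 2S is chosen by trial on a model). Et3SiOTf and 2,6-lutidine give the triethylsilyl ether F3, and CuCl2 in buffered aqueous THF releases the α-silyloxy aldehyde F4. CrCl2 with catalytic NiCl2 at high dilution closes the ten-membered allylic alcohol F5 (both C3 epimers), Dess–Martin oxidation gives the silylated enone F6, and HF·pyridine at 0 °C removes the triethylsilyl group in the presence of the hindered C9 silyl ether to return 27.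

2. Step 19. Hydrogen may add to the wrong face of the C10 methylene (poor or reversed facial selectivity under steric approach control). The fallback sets out from 29 and rejoins at 30, replacing steric control by hydroxyl-directed delivery. Bu4NF in THF should give the free allylic alcohol F7. Hydrogenation with the cationic complex [Rh(nbd)(dppb)]BF4 (H2, 40 atm, CH2Cl2) delivers hydrogen to the face on which the C9 oxygen sits, the face the silyl ether blocks in 29, to give the (10R)-alcohol F8. For a given ring conformation the two modes are complementary, so the one that gives 10R is kept. TBSOTf and 2,6-lutidine then return 30.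

3. Step 12. The basic, hindered iodo-ylide may epimerise C6 of the α-acyloxy aldehyde, convert it poorly, or erode the Z selectivity. The fallback sets out from 16 and rejoins at 24. Non-basic Ramirez olefination (CBr4, PPh3, 2,6-lutidine, CH2Cl2, 0 °C) should give the 1,1-dibromoalkene F9. Trans-selective Negishi monomethylation (Me2Zn, Pd(t-Bu3P)2 cat., THF) replaces only the bromine trans to C6 and gives the Z-bromoalkene F10; oxidative addition of zerovalent palladium into that C–Br bond is far faster than ionisation of the allylic lactone. Acetal cleavage as in step 13 passes through the collidinium salt F11 to the bromoalkene aldehyde F12, and the chromium-mediated closure (CrCl2, more NiCl2, DMSO, 50 °C) gives 24.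

Further compounds
F1 | step 16 | SAMP or RAMP hydrazone of aldehyde 23 (hand of the auxiliary not drawn in F1–F3) | O=C1C[C@H](C[C@H](O[Si](C)(C)C(C)(C)C)C(=C)COC/C=N/N2CCCC2COC)[C@@H](/C=C(/C)\I)O1
F2 | step 16 | (2S)-α-hydroxy hydrazone after the open-chain [2,3]-shift (C1–C2 bond made, C10=C14H2) | O=C1C[C@H](C[C@H](O[Si](C)(C)C(C)(C)C)C(=C)C[C@H](O)/C=N/N2CCCC2COC)[C@@H](/C=C(/C)\I)O1
F3 | step 16 | 2-O-triethylsilyl ether of F2 | O=C1C[C@H](C[C@H](O[Si](C)(C)C(C)(C)C)C(=C)C[C@H](O[Si](CC)(CC)CC)/C=N/N2CCCC2COC)[C@@H](/C=C(/C)\I)O1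
F4 | step 16 | (2S)-2-(triethylsilyloxy) aldehyde (C3 aldehyde, Z-iodoalkene) | O=C1C[C@H](C[C@H](O[Si](C)(C)C(C)(C)C)C(=C)C[C@H](O[Si](CC)(CC)CC)C=O)[C@@H](/C=C(/C)\I)O1
F5 | step 16 | ten-membered allylic alcohol, 2-O-triethylsilyl, 9-O-TBS, C3 epimers | C1C(=O)O[C@@H]2/C=C(/C)C(O)[C@@H](O[Si](CC)(CC)CC)CC(=C)[C@@H](O[Si](C)(C)C(C)(C)C)C[C@@H]12
F6 | step 16 | 2-O-triethylsilyl ether of 27 | C1C(=O)O[C@@H]2/C=C(/C)C(=O)[C@@H](O[Si](CC)(CC)CC)CC(=C)[C@@H](O[Si](C)(C)C(C)(C)C)C[C@@H]12
F7 | step 19 | 9-alcohol of acetonide 29 (C10=C14H2) | C1C(=O)O[C@@H]2/C=C(/C)[C@H]3OC(C)(C)O[C@H]3CC(=C)[C@@H](O)C[C@@H]12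
F8 | step 19 | (10R)-10,14-dihydro 9-alcohol | C1C(=O)O[C@@H]2/C=C(/C)[C@H]3OC(C)(C)O[C@H]3C[C@@H](C)[C@@H](O)C[C@@H]12
F9 | step 12 | 5-(2,2-dibromovinyl) lactone from 16 | O=C1C[C@H](C[C@H](O[Si](C)(C)C(C)(C)C)C(=C)COCC(OC)OC)[C@@H](C=C(Br)Br)O1
F10 | step 12 | 5-[(Z)-2-bromoprop-1-en-1-yl] lactone acetal | O=C1C[C@H](C[C@H](O[Si](C)(C)C(C)(C)C)C(=C)COCC(OC)OC)[C@@H](/C=C(/C)\Br)O1
F11 | step 12 | collidinium triflate from F10 | O=C1C[C@H](C[C@H](O[Si](C)(C)C(C)(C)C)C(=C)COCC(OC)[n+]2c(C)cc(C)cc2C)[C@@H](/C=C(/C)\Br)O1.[O-]S(=O)(=O)C(F)(F)F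
F12 | step 12 | bromoalkene aldehyde (bromo analogue of 23) | O=C1C[C@H](C[C@H](O[Si](C)(C)C(C)(C)C)C(=C)COCC=O)[C@@H](/C=C(/C)\Br)O1
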